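**Retrosynthetic overview**
1. The ten-membered carbocycle is closed last by ring-closing metathesis across C4=C5 (ring-cis, Z) of a seco-triene.
2. The C8 epoxyangelate is attached by Mitsunobu inversion with (2R,3R)-epoxyangelic acid, itself made by Sharpless epoxidation of angelyl alcohol.
3. The C7–C8 bond and the α-methylene-γ-lactone come from a Zn-Barbier allylation of a C8 aldehyde (C1–C4, C8–C10, C14, C15) with a 3-(bromomethyl)butenolide (C5–C7, C11–C13).
4. The aldehyde comes from an E-selective Wittig reaction of an (S)-β-silyloxy aldehyde; the bromolactone comes from acylation and RCM of (S)-hexa-1,4-dien-3-ol.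
5. Ring order: butenolide (RCM), then α-methylene-γ-butyrolactone (Barbier, allylic transposition), then the ten-membered ring (RCM).

Assumption: germacrane numbering is used (lactone carbonyl C12, exocyclic methylene C13, ester carbon C14), and the tartrate senses follow the standard Sharpless model (L-(+)-tartrate gives 2S,3S epoxides from E-allylic primary alcohols).

**Route**

Step 1
Reactants: 1 (2E)-but-2-enal; 2 vinylmagnesium bromide
Product: 3 rac-(4E)-hexa-1,4-dien-3-ol
Conditions: THF, −78 → 0 °C; aq. NH4Cl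
Reagents that add atoms: none
Why: Grignard 1,2-addition to the enal gives the bis-allylic carbinol as a racemate, which is resolved in the next step.

Step 2
Reactants: 3 rac-(4E)-hexa-1,4-dien-3-ol
Product: 4 (3S,4E)-hexa-1,4-dien-3-ol
Conditions: Ti(OiPr)4 (0.15 equiv), D-(−)-DIPT (0.18 equiv), t-BuOOH (0.6 equiv), 4 Å MS, CH2Cl2, −20 °C, stopped at about 55–60 % conversion
Reagents that add atoms: none
Why: Sharpless kinetic resolution: with D-(−)-tartrate the 3R enantiomer is epoxidised quickly at its E-propenyl group, whereas the 3S enantiomer has only its much slower vinyl group matched and is recovered in high ee.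

Step 3
Reactants: 4 (3S,4E)-hexa-1,4-dien-3-ol; 5 2-(bromomethyl)prop-2-enoic acid
Product: 7 (3S,4E)-hexa-1,4-dien-3-yl 2-(bromomethyl)prop-2-enoate, via acid chloride 6 (not isolated)
Conditions: 5, (COCl)2, cat. DMF, CH2Cl2, 0 °C → rt; then 4, i-Pr2NEt, CH2Cl2, −78 → 0 °C
Reagents that add atoms: none
Why: O-acylation by the acid chloride leaves the carbinol C–O bond intact (retention), and the hindered base avoids SN2' attack on the allylic bromide.

Step 4
Reactants: 7 (3S,4E)-hexa-1,4-dien-3-yl 2-(bromomethyl)prop-2-enoate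
Product: 8 (5R)-3-(bromomethyl)-5-[(1E)-prop-1-en-1-yl]furan-2(5H)-one
Conditions: Grubbs II (5 mol %), CH2Cl2 (0.01 M), 40 °C
Reagents that add atoms: none
Why: Ring-closing metathesis: Ru loads on the terminal vinyl and closes onto the acrylate to the butenolide with loss of ethene, the slower E-propenyl group is kept as the later metathesis handle, and the neutral conditions preserve the γ-stereocentre.

Step 5
Reactants: 9 tert-butyl acetate; 10 methacrolein
Product: 12 rac-tert-butyl 3-hydroxy-4-methylpent-4-enoate, via lithium enolate 11 (not isolated)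
Conditions: LDA, THF, −78 °C; then 10; aq. NH4Cl
Reagents that add atoms: none
Why: Aldol addition of the ester lithium enolate occurs 1,2 to the enal and gives the racemic allylic alcohol.

Step 6
Reactants: 12 rac-tert-butyl 3-hydroxy-4-methylpent-4-enoate
Product: 13 tert-butyl (3S)-3-hydroxy-4-methylpent-4-enoate
Conditions: Ti(OiPr)4 (0.15 equiv), D-(−)-DIPT (0.18 equiv), t-BuOOH (0.6 equiv), 4 Å MS, CH2Cl2, −20 °C
Reagents that add atoms: none
Why: Sharpless kinetic resolution: with D-(−)-tartrate the 3R enantiomer is epoxidised at the isopropenyl group (erythro epoxy alcohol) and the 3S alcohol, which becomes C3 of the target, is recovered.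

Step 7
Reactants: 13 tert-butyl (3S)-3-hydroxy-4-methylpent-4-enoate
Product: 14 tert-butyl (3S)-3-[(tert-butyldimethylsilyl)oxy]-4-methylpent-4-enoate
Conditions: TBSCl, imidazole, DMF, rt
Reagents that add atoms: tert-butyldimethylsilyl chloride, CC(C)(C)[Si](C)(C)Cl
Why: Silylation of the secondary allylic alcohol gives an ether that survives all steps up to the fluoride deprotection.

Step 8
Reactants: 14 tert-butyl (3S)-3-[(tert-butyldimethylsilyl)oxy]-4-methylpent-4-enoate
Product: 15 (3S)-3-[(tert-butyldimethylsilyl)oxy]-4-methylpent-4-enal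
Conditions: DIBAL-H (1.1 equiv), CH2Cl2, −78 °C; Rochelle salt
Reagents that add atoms: none
Why: DIBAL half-reduction: the tetrahedral aluminium hemiacetal of the tert-butyl ester is stable at −78 °C and releases the aldehyde only on work-up.

Step 9
Reactants: 16 methyl (triphenylphosphoranylidene)acetate (2 equiv); 17 allyl bromoacetate
Product: 19 4-allyl 1-methyl 2-(triphenylphosphoranylidene)butanedioate, via phosphonium bromide 18 (not isolated)
Conditions: EtOAc, reflux; filter off the precipitated phosphonium salt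
Reagents that add atoms: none
Why: C-alkylation of the stabilised ylide followed by Bestmann transylidation by the second equivalent of 16 gives the substituted stabilised ylide with two differentiated esters.

Step 10
Reactants: 15 (3S)-3-[(tert-butyldimethylsilyl)oxy]-4-methylpent-4-enal; 19 4-allyl 1-methyl 2-(triphenylphosphoranylidene)butanedioate
Product: 20 4-allyl 1-methyl (2E)-2-[(3S)-3-[(tert-butyldimethylsilyl)oxy]-4-methylpent-4-en-1-ylidene]butanedioate
Conditions: toluene, 90 °C
Reagents that add atoms: none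
Why: Wittig olefination with an α-substituted stabilised ylide gives the E-trisubstituted enoate (chain trans to CO2Me, the C1=C10 geometry of the target) under neutral conditions that do not eliminate the β-silyloxy group.

Step 11
Reactants: 20 4-allyl 1-methyl (2E)-2-[(3S)-3-[(tert-butyldimethylsilyl)oxy]-4-methylpent-4-en-1-ylidene]butanedioate
Product: 21 (3E,6S)-6-[(tert-butyldimethylsilyl)oxy]-3-(methoxycarbonyl)-7-methylocta-3,7-dienoic acid
Conditions: Pd(PPh3)4 (3 mol %), morpholine, THF, rt; work-up at pH 4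
Reagents that add atoms: none
Why: Tsuji–Trost deallylation removes only the allyl ester through a π-allyl-Pd complex trapped by morpholine, leaving the conjugated methyl ester, the silyl ether and the olefins untouched.

Step 12
Reactants: 21 (3E,6S)-6-[(tert-butyldimethylsilyl)oxy]-3-(methoxycarbonyl)-7-methylocta-3,7-dienoic acid
Product: 23 methyl (2E,5S)-5-[(tert-butyldimethylsilyl)oxy]-2-(2-hydroxyethyl)-6-methylhepta-2,6-dienoate, via mixed anhydride 22 (not isolated)
Conditions: i-BuOCOCl, N-methylmorpholine, THF, −15 °C; then NaBH4, THF/H2O, −15 → 0 °C; AcOH quench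
Reagents that add atoms: none
Why: Mixed-anhydride activation followed by borohydride reduction reduces the free acid chemoselectively in the presence of the conjugated ester and the 1,1-disubstituted olefin, and the cold acidic quench limits lactonisation of the γ-hydroxy ester.

Step 13
Reactants: 23 methyl (2E,5S)-5-[(tert-butyldimethylsilyl)oxy]-2-(2-hydroxyethyl)-6-methylhepta-2,6-dienoate
Product: 24 methyl (2E,5S)-5-[(tert-butyldimethylsilyl)oxy]-6-methyl-2-(2-oxoethyl)hepta-2,6-dienoate
Conditions: Dess–Martin periodinane, NaHCO3, CH2Cl2, 0 °C → rt; used at once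
Reagents that add atoms: none
Why: Buffered Dess–Martin oxidation gives the β,γ-unsaturated aldehyde without base or acid that would move the double bond into conjugation.

Step 14
Reactants: 25 methyl (2Z)-2-methylbut-2-enoate (methyl angelate)
Product: 26 (2Z)-2-methylbut-2-en-1-ol (angelyl alcohol)
Conditions: DIBAL-H (2.2 equiv), Et2O, −78 → 0 °C; Rochelle salt
Reagents that add atoms: none
Why: DIBAL 1,2-reduction of the enoate gives the allylic alcohol with the Z geometry retained.

Step 15
Reactants: 26 (2Z)-2-methylbut-2-en-1-ol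
Product: 27 [(2S,3R)-2,3-dimethyloxiran-2-yl]methanol
Conditions: Ti(OiPr)4 (cat.), L-(+)-DET, t-BuOOH, 4 Å MS, CH2Cl2, −20 °C
Reagents that add atoms: tert-butyl hydroperoxide, CC(C)(C)OO
Why: Sharpless asymmetric epoxidation with L-(+)-tartrate delivers oxygen to the face that gives the 2S,3R epoxy alcohol, and the syn addition keeps the two methyl groups trans as in the Z olefin.

Step 16
Reactants: 27 [(2S,3R)-2,3-dimethyloxiran-2-yl]methanol
Product: 29 (2R,3R)-2,3-dimethyloxirane-2-carboxylic acid, via epoxy aldehyde 28 (not isolated)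
Conditions: TEMPO (cat.), PhI(OAc)2 (2.2 equiv), MeCN/H2O 1:1, rt; used at once
Reagents that add atoms: water, O
Why: TEMPO/oxoammonium oxidation takes the primary alcohol through the aldehyde hydrate to the acid without touching the epoxide; the descriptor at C2 changes from S to R only through CIP priorities.

Step 17
Reactants: 8 (5R)-3-(bromomethyl)-5-[(1E)-prop-1-en-1-yl]furan-2(5H)-one; 24 methyl (2E,5S)-5-[(tert-butyldimethylsilyl)oxy]-6-methyl-2-(2-oxoethyl)hepta-2,6-dienoate
Product: 31 methyl (2E,5S)-5-[(tert-butyldimethylsilyl)oxy]-2-{(2S)-2-hydroxy-2-[(2R,3R)-4-methylidene-5-oxo-2-[(1E)-prop-1-en-1-yl]oxolan-3-yl]ethyl}-6-methylhepta-2,6-dienoate, via allylzinc bromide 30 (not isolated)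
Conditions: Zn dust, THF/sat. aq. NH4Cl (2:1), 0 °C → rt
Reagents that add atoms: none
Why: Zinc Barbier allylation: the allylzinc reacts through its ring γ-carbon with allylic transposition to the α-methylene lactone, anti to the C6 propenyl group (trans lactone, 7R), and a Zimmerman–Traxler chair with the ring-locked E-type allyl unit and the aldehyde chain equatorial gives the anti carbinol (8S).

Step 18
Reactants: 31 the 8S alcohol from step 17; 29 (2R,3R)-2,3-dimethyloxirane-2-carboxylic acid
Product: 32 methyl (2E,5S)-5-[(tert-butyldimethylsilyl)oxy]-2-{(2R)-2-{[(2R,3R)-2,3-dimethyloxirane-2-carbonyl]oxy}-2-[(2R,3R)-4-methylidene-5-oxo-2-[(1E)-prop-1-en-1-yl]oxolan-3-yl]ethyl}-6-methylhepta-2,6-dienoate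
Conditions: PPh3, DIAD, toluene, 0 °C → rt
Reagents that add atoms: none
Why: Mitsunobu esterification: the epoxy carboxylate displaces the C8 oxyphosphonium by SN2, installing the ester and inverting 8S to the required 8R in one operation.

Step 19
Reactants: 32 the silyl-protected epoxyangelate from step 18
Product: 33 methyl (2E,5S)-2-{(2R)-2-{[(2R,3R)-2,3-dimethyloxirane-2-carbonyl]oxy}-2-[(2R,3R)-4-methylidene-5-oxo-2-[(1E)-prop-1-en-1-yl]oxolan-3-yl]ethyl}-5-hydroxy-6-methylhepta-2,6-dienoate
Conditions: HF·pyridine, excess pyridine, THF, 0 °C → rt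
Reagents that add atoms: none
Why: Buffered fluoride desilylation frees the C3 allylic alcohol without opening the epoxide, adding to the α-methylene lactone or moving an acyl group.

Step 20
Reactants: 33 the seco-triene alcohol from step 19
Product: 34 CNP0143679.1, the (3S,6R,7R,8R)-germacra-1(10)E,4Z,11(13)-trien-6,12-olide with 3-OH, 8-O-(2R,3R)-epoxyangelate and C14 methyl ester
Conditions: Hoveyda–Grubbs II (15 mol %), 1,4-benzoquinone (20 mol %), toluene (1 mM), 80 °C
Reagents that add atoms: none
Why: Ring-closing metathesis between the C6 propenyl and the C4 isopropenyl groups (free allylic OH assisting, propene lost) closes the ten-membered ring, and the medium ring takes the new trisubstituted olefin in the ring-cis (4Z) geometry; no stereocentre is touched.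

**Compound list**
1 | (2E)-but-2-enal (crotonaldehyde) | C/C=C/C=O | starting material
2 | vinylmagnesium bromide | C=C[Mg]Br | starting material
3 | rac-(4E)-hexa-1,4-dien-3-ol | C=CC(O)/C=C/C | intermediate
4 | (3S,4E)-hexa-1,4-dien-3-ol | C=C[C@H](O)/C=C/C | intermediate
5 | 2-(bromomethyl)prop-2-enoic acid | C=C(CBr)C(=O)O | starting material
6 | 2-(bromomethyl)prop-2-enoyl chloride | C=C(CBr)C(=O)Cl | intermediate
7 | (3S,4E)-hexa-1,4-dien-3-yl 2-(bromomethyl)prop-2-enoate | C=C(CBr)C(=O)O[C@@H](C=C)/C=C/C | intermediate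
8 | (5R)-3-(bromomethyl)-5-[(1E)-prop-1-en-1-yl]furan-2(5H)-one | O=C1O[C@H](/C=C/C)C=C1CBr | intermediate
9 | tert-butyl acetate | CC(=O)OC(C)(C)C | starting material
10 | methacrolein | CC(=C)C=O | starting material
11 | lithium enolate of tert-butyl acetate | C=C(O[Li])OC(C)(C)C | intermediate
12 | rac-tert-butyl 3-hydroxy-4-methylpent-4-enoate | CC(=C)C(O)CC(=O)OC(C)(C)C | intermediate
13 | tert-butyl (3S)-3-hydroxy-4-methylpent-4-enoate | CC(=C)[C@@H](O)CC(=O)OC(C)(C)C | intermediate
14 | tert-butyl (3S)-3-[(tert-butyldimethylsilyl)oxy]-4-methylpent-4-enoate | CC(=C)[C@@H](O[Si](C)(C)C(C)(C)C)CC(=O)OC(C)(C)C | intermediate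
15 | (3S)-3-[(tert-butyldimethylsilyl)oxy]-4-methylpent-4-enal | CC(=C)[C@@H](O[Si](C)(C)C(C)(C)C)CC=O | intermediate
16 | methyl (triphenylphosphoranylidene)acetate | COC(=O)C=P(c1ccccc1)(c1ccccc1)c1ccccc1 | starting material
17 | allyl bromoacetate | C=CCOC(=O)CBr | starting material
18 | [4-(allyloxy)-1-methoxy-1,4-dioxobutan-2-yl]triphenylphosphonium bromide | COC(=O)C(CC(=O)OCC=C)[P+](c1ccccc1)(c1ccccc1)c1ccccc1.[Br-] | intermediate
19 | 4-allyl 1-methyl 2-(triphenylphosphoranylidene)butanedioate | COC(=O)C(CC(=O)OCC=C)=P(c1ccccc1)(c1ccccc1)c1ccccc1 | intermediate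
20 | 4-allyl 1-methyl (2E)-2-[(3S)-3-[(tert-butyldimethylsilyl)oxy]-4-methylpent-4-en-1-ylidene]butanedioate | C=CCOC(=O)C/C(C(=O)OC)=C\C[C@H](O[Si](C)(C)C(C)(C)C)C(C)=C | intermediate
21 | (3E,6S)-6-[(tert-butyldimethylsilyl)oxy]-3-(methoxycarbonyl)-7-methylocta-3,7-dienoic acid | OC(=O)C/C(C(=O)OC)=C\C[C@H](O[Si](C)(C)C(C)(C)C)C(C)=C | intermediate
22 | isobutyl carbonic mixed anhydride of 21 | CC(C)COC(=O)OC(=O)C/C(C(=O)OC)=C\C[C@H](O[Si](C)(C)C(C)(C)C)C(C)=C | intermediate
23 | methyl (2E,5S)-5-[(tert-butyldimethylsilyl)oxy]-2-(2-hydroxyethyl)-6-methylhepta-2,6-dienoate | OCC/C(C(=O)OC)=C\C[C@H](O[Si](C)(C)C(C)(C)C)C(C)=C | intermediate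
24 | methyl (2E,5S)-5-[(tert-butyldimethylsilyl)oxy]-6-methyl-2-(2-oxoethyl)hepta-2,6-dienoate | O=CC/C(C(=O)OC)=C\C[C@H](O[Si](C)(C)C(C)(C)C)C(C)=C | intermediate
25 | methyl (2Z)-2-methylbut-2-enoate (methyl angelate) | C/C=C(/C)C(=O)OC | starting material
26 | (2Z)-2-methylbut-2-en-1-ol | C/C=C(/C)CO | intermediate
27 | [(2S,3R)-2,3-dimethyloxiran-2-yl]methanol | OC[C@]1(C)O[C@@H]1C | intermediate
28 | (2R,3R)-2,3-dimethyloxirane-2-carbaldehyde | O=C[C@]1(C)O[C@@H]1C | intermediate
29 | (2R,3R)-2,3-dimethyloxirane-2-carboxylic acid | OC(=O)[C@]1(C)O[C@@H]1C | intermediate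
30 | {(5R)-2-oxo-5-[(1E)-prop-1-en-1-yl]-2,5-dihydrofuran-3-yl}methylzinc bromide | O=C1O[C@H](/C=C/C)C=C1C[Zn]Br | intermediate
31 | methyl (2E,5S)-5-[(tert-butyldimethylsilyl)oxy]-2-{(2S)-2-hydroxy-2-[(2R,3R)-4-methylidene-5-oxo-2-[(1E)-prop-1-en-1-yl]oxolan-3-yl]ethyl}-6-methylhepta-2,6-dienoate | C=C1C(=O)O[C@H](/C=C/C)[C@H]1[C@@H](O)C/C(C(=O)OC)=C\C[C@H](O[Si](C)(C)C(C)(C)C)C(C)=C | intermediate
32 | methyl (2E,5S)-5-[(tert-butyldimethylsilyl)oxy]-2-{(2R)-2-{[(2R,3R)-2,3-dimethyloxirane-2-carbonyl]oxy}-2-[(2R,3R)-4-methylidene-5-oxo-2-[(1E)-prop-1-en-1-yl]oxolan-3-yl]ethyl}-6-methylhepta-2,6-dienoate | C=C1C(=O)O[C@H](/C=C/C)[C@H]1[C@H](OC(=O)[C@]2(C)O[C@@H]2C)C/C(C(=O)OC)=C\C[C@H](O[Si](C)(C)C(C)(C)C)C(C)=C | intermediate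
33 | methyl (2E,5S)-2-{(2R)-2-{[(2R,3R)-2,3-dimethyloxirane-2-carbonyl]oxy}-2-[(2R,3R)-4-methylidene-5-oxo-2-[(1E)-prop-1-en-1-yl]oxolan-3-yl]ethyl}-5-hydroxy-6-methylhepta-2,6-dienoate | C=C1C(=O)O[C@H](/C=C/C)[C@H]1[C@H](OC(=O)[C@]2(C)O[C@@H]2C)C/C(C(=O)OC)=C\C[C@H](O)C(C)=C | intermediate
34 | CNP0143679.1: methyl (3S,6R,7R,8R)-8-{[(2R,3R)-2,3-dimethyloxirane-2-carbonyl]oxy}-3-hydroxy-germacra-1(10)E,4Z,11(13)-trien-6,12-olid-14-oate | C=C1C(=O)O[C@@H]2/C=C(/C)[C@@H](O)C/C=C(/C(=O)OC)C[C@@H](OC(=O)[C@]3(C)O[C@@H]3C)[C@@H]12 | target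

**Totals and risks**
Total step count: 20. Longest linear sequence: 12 steps (steps 5–8, 10–13, 17–20).

Step 17 (Barbier coupling). The risks are modest control at C8 and isomerisation of the β,γ-unsaturated aldehyde. The fallback sets out from 8 and 24 and couples them through a Lewis-acid open transition state instead of the zinc chair. Bromide 8 is stannylated with hexabutylditin and Pd(PPh3)4 to the allylstannane (5R)-5-[(1E)-prop-1-en-1-yl]-3-[(tributylstannyl)methyl]furan-2(5H)-one F1. F1 adds to 24 with BF3·OEt2 in CH2Cl2 at −78 °C (antiperiplanar open transition state, syn-selective, still anti to the C6 group) and gives the 8R alcohol methyl (2E,5S)-5-[(tert-butyldimethylsilyl)oxy]-2-{(2R)-2-hydroxy-2-[(2R,3R)-4-methylidene-5-oxo-2-[(1E)-prop-1-en-1-yl]oxolan-3-yl]ethyl}-6-methylhepta-2,6-dienoate F2. F2 is acylated with retention by acid 29 under Yamaguchi conditions (2,4,6-trichlorobenzoyl chloride, Et3N, DMAP), and the route is rejoined at 32.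

Step 18 (Mitsunobu inversion). The risks are E2 elimination toward the dienoate and partial retention with the hindered α,α-disubstituted acid. The fallback sets out from 31 and separates activation from displacement. Alcohol 31 is converted with ClCH2SO2Cl and pyridine into the C8 chloromethanesulfonate of 31 F3. F3 is displaced by the caesium salt of 29 (Cs2CO3, 18-crown-6, toluene, 60 °C) in an SN2 reaction with inversion, and the route is rejoined at 32.

Step 20 (macrocyclic RCM). The risks are slow closure of the trisubstituted olefin, dimerisation and Ru–H isomerisation of the free allylic alcohol. The fallback sets out from 32 and closes the ring on the silyl ether before the alcohol is unveiled. RCM of 32 (Grubbs II, toluene, 1 mM, 100 °C) gives the 3-O-tert-butyldimethylsilyl ether of 34 F4. F4 is desilylated with HF·pyridine, and the route is rejoined at 34.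

**Further compounds**
F1 | step 17 | (5R)-5-[(1E)-prop-1-en-1-yl]-3-[(tributylstannyl)methyl]furan-2(5H)-one | O=C1O[C@H](/C=C/C)C=C1C[Sn](CCCC)(CCCC)CCCC
F2 | step 17 | methyl (2E,5S)-5-[(tert-butyldimethylsilyl)oxy]-2-{(2R)-2-hydroxy-2-[(2R,3R)-4-methylidene-5-oxo-2-[(1E)-prop-1-en-1-yl]oxolan-3-yl]ethyl}-6-methylhepta-2,6-dienoate | C=C1C(=O)O[C@H](/C=C/C)[C@H]1[C@H](O)C/C(C(=O)OC)=C\C[C@H](O[Si](C)(C)C(C)(C)C)C(C)=C
F3 | step 18 | C8 chloromethanesulfonate of 31 | C=C1C(=O)O[C@H](/C=C/C)[C@H]1[C@@H](OS(=O)(=O)CCl)C/C(C(=O)OC)=C\C[C@H](O[Si](C)(C)C(C)(C)C)C(C)=C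
F4 | step 20 | 3-O-tert-butyldimethylsilyl ether of 34 | C=C1C(=O)O[C@@H]2/C=C(/C)[C@@H](O[Si](C)(C)C(C)(C)C)C/C=C(/C(=O)OC)C[C@@H](OC(=O)[C@]3(C)O[C@@H]3C)[C@@H]12
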